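## Retrosynthetic overview

1. Numbering: C1 = C(OH)(C7H2OBz), C2 = CHOH, C3 and C4 = CH2, C5 = CHOBz, C6 = CHOH (carbocycle = ring A). The route rests on tertiary carbinol C1 sitting next to oxygenated C6, while C7–C1–C2 carries the oxygen pattern of dihydroxyacetone. With C6 at the ketone level, C1–C6 is a bond between an acyl anion (C6) and a ketone (C1).
2. Endgame: on the bicyclic α-ketol, the C5 oxygen (Rubottom oxidation) and the C6 hydrogen (hydroxyl-directed reduction) both enter from the face that carries the C1 hydroxyl. The C5 benzoate is installed between these two steps and the C7 benzoate last.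
3. Key disconnection C1–C6: a carbene-catalysed crossed benzoin reaction of a dioxanone keto-aldehyde closes ring A onto the 1,3-dioxane (ring B).
4. Disconnection C2–C3: RAMP-hydrazone alkylation of 2,2-dimethyl-1,3-dioxan-5-one with 5-bromopent-1-ene sets C2. A single ozonolysis then unmasks both carbonyl groups.
5. Ring order: ring B is bought, ring A is closed in step 4, and ring B is opened in step 9.

Key step: step 4

Assumption: both enantiomers of the cis-aminoindanol-derived N-pentafluorophenyl triazolium tetrafluoroborate (C18H11BF9N3O) are commercial. The salt, SMILES F[B-](F)(F)F.Fc1c(F)c(F)c(F)c(F)c1-[n+]1cn2c(n1)COC1Cc3ccccc3C12, is used as the enantiomer found by trial to be matched to (R)-configured C2. The axial preference of the dioxanone itself acts in the required sense in any case.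

Remark: "top face" means the face of ring A that carries the C1 hydroxyl. In the cis-fused bicycle this is the convex face, because ring B hangs from the axial C2–O bond on the other side.

## Route

Step 1
Reactants: 1 2,2-dimethyl-1,3-dioxan-5-one; 2 (R)-1-amino-2-(methoxymethyl)pyrrolidine (RAMP)
Product: 3 (2R)-N-(2,2-dimethyl-1,3-dioxan-5-ylidene)-2-(methoxymethyl)pyrrolidin-1-amine
Conditions: benzene, Dean–Stark, reflux
Reagents that add atoms: none
Why: Hydrazone condensation of an unhindered ketone with the N-amino group is driven by azeotropic removal of water, opens the Enders SAMP/RAMP sequence, and forms no stereocentre.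

Step 2
Reactants: 3 RAMP hydrazone; 4 5-bromopent-1-ene
Product: 6 (2R)-N-[(4R)-2,2-dimethyl-4-(pent-4-en-1-yl)-1,3-dioxan-5-ylidene]-2-(methoxymethyl)pyrrolidin-1-amine, via lithium azaenolate 5 (not isolated)
Conditions: t-BuLi (1.1 equiv), THF, −78 °C; then 4, −100 °C to rt
Reagents that add atoms: none
Why: In this Enders RAMP-hydrazone alkylation the lithium azaenolate is held rigid by chelation to the methoxymethyl arm, so the primary bromide is displaced (SN2) from the open face only, which forms C2–C3 and sets C2 as R, the sense RAMP gives with this dioxanone.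

Step 3
Reactants: 6 alkylated RAMP hydrazone
Product: 8 (4R)-2,2-dimethyl-4-(4-oxobutyl)-1,3-dioxan-5-one, via keto ozonide 7 (not isolated)
Conditions: O3, CH2Cl2, −78 °C; then Me2S, −78 °C to rt; used without delay
Reagents that add atoms: ozone, [O-][O+]=O
Why: Ozone cleaves the C=N bond oxidatively (ketone plus nitrosamine) and the terminal alkene by Criegee ozonolysis with reductive Me2S work-up, all under cold neutral conditions that spare the ketal and do not epimerise the α-alkoxy centre C2.

Step 4
Reactants: 8 (4R)-2,2-dimethyl-4-(4-oxobutyl)-1,3-dioxan-5-one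
Product: 10 (4aS,8aR)-4a-hydroxy-2,2-dimethylhexahydro-4H-1,3-benzodioxin-5-one (cis-fused α-ketol: C6 ketone and C1 tertiary alcohol), via Breslow hydroxy-enamine 9 (not isolated)
Conditions: cis-5a,10b-dihydro-2-(pentafluorophenyl)-4H,6H-indeno[2,1-b]-1,2,4-triazolo[4,3-d]-1,4-oxazinium tetrafluoroborate (10 mol %, the matched enantiomer), Et3N (10 mol %), toluene (0.02 M), argon, rt
Reagents that add atoms: none
Why: The carbene freed from the triazolium salt adds to the C6 aldehyde, a proton shift gives hydroxy-enamine 9, its nucleophilic C6 attacks the C1 ketone, and proton transfer with loss of the carbene releases 10. This is the intramolecular crossed aldehyde–ketone benzoin reaction, established for aliphatic and enolisable keto-aldehydes that close five- and six-membered tertiary α-ketols. Ring A (C1–C6) closes in a 6-exo-trig mode onto ring B. The new stereocentre C1 is controlled first by C2: with the side chain equatorial on the dioxanone chair, the tether reaches C1 along the axial trajectory that nucleophiles prefer on 1,3-dioxan-5-ones (no syn-axial C–H bonds, no torsional strain), so C6 ends axial on ring B, the C1 hydroxyl ends trans to the C2 oxygen and the fusion is cis, while the indane wall of the catalyst is chosen to shield the other ketone face. Chemoselectivity is built in, because only the aldehyde can become the acyl-anion equivalent, and the ketone, made more electrophilic by its two α-oxygens, is the only acceptor within reach at this dilution. The electron-poor N-C6F5 azolium needs only a catalytic weak amine, which keeps aldol closure through C5 and epimerisation at C2 slow, and C2 is no longer α to a carbonyl once the ring has closed.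

Step 5
Reactants: 10 cis-fused α-ketol
Product: 11 (4aS,8aR)-2,2-dimethyl-5-[(triisopropylsilyl)oxy]-4,7,8,8a-tetrahydro-4aH-1,3-benzodioxin-4a-ol (C5=C6 silyl enol ether with free C1 hydroxyl)
Conditions: i-Pr3SiOTf (1.2 equiv), Et3N (2 equiv), CH2Cl2, 0 °C to rt
Reagents that add atoms: triisopropylsilyl triflate, CC(C)[Si](C(C)C)(C(C)C)OS(=O)(=O)C(F)(F)F
Why: Soft enolisation with a silyl triflate and an amine can only run toward C5 because C1 is quaternary, and the triisopropylsilyl group is too bulky to silylate a tertiary alcohol, so the C1 hydroxyl stays free as the directing group for step 6.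

Step 6
Reactants: 11 silyl enol ether
Product: 14 (4aS,6R,8aR)-4a,6-dihydroxy-2,2-dimethylhexahydro-4H-1,3-benzodioxin-5-one (C5 hydroxyl cis to C1 hydroxyl), via silyloxy epoxide 12 (not isolated), via C5 silyl ether 13 (not isolated)
Conditions: mCPBA (1.1 equiv), CH2Cl2, −20 to 0 °C; crude, then Bu4NF/AcOH (1:1), THF, 0 °C
Reagents that add atoms: mCPBA, O=C(OO)c1cccc(Cl)c1
Why: In this Rubottom oxidation the peracid is hydrogen-bonded to the pseudoaxial allylic C1 hydroxyl (Henbest direction) and approaches the convex top face, which is also the stereoelectronically favoured axial side of C5, so the C5 oxygen is set cis to the C1 hydroxyl (5R) before silyl migration and acid-buffered fluoride cleavage free it without enolisation.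

Step 7
Reactants: 14 C5-hydroxy ketol; 15 benzoyl chloride
Product: 16 (4aS,6R,8aR)-4a-hydroxy-2,2-dimethyl-5-oxohexahydro-4H-1,3-benzodioxin-6-yl benzoate
Conditions: 15 (1.2 equiv), pyridine, CH2Cl2, 0 °C
Reagents that add atoms: none
Why: Acylation with an acid chloride in pyridine takes the only secondary hydroxyl while the tertiary C1 hydroxyl is inert, and C5 should hold its configuration because its C–H bond is equatorial, lies near the carbonyl plane and is therefore kinetically poorly acidic.

Step 8
Reactants: 16 C5-benzoyloxy ketol
Product: 18 (4aR,5S,6R,8aR)-4a,5-dihydroxy-2,2-dimethylhexahydro-4H-1,3-benzodioxin-6-yl benzoate (the 4a descriptor changes only through ligand ranking), via alkoxyborohydride 17 (not isolated)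
Conditions: Me4NBH(OAc)3 (5 equiv), MeCN/AcOH (1:1), −20 °C
Reagents that add atoms: none
Why: In this Evans–Saksena hydroxyl-directed reduction the axial C1 hydroxyl replaces an acetate on boron and hands the hydride to the neighbouring C6 carbonyl from the top face, so the new C6 hydroxyl is trans to both the C1 hydroxyl and the C5 benzoate (6S), while the reagent leaves the ester and ketal alone and the trans-diaxial C5/C6 pair cannot exchange the benzoyl group.

Step 9
Reactants: 18 acetonide diol benzoate
Product: 19 (1R,2S,3S,4R)-2,3,4-trihydroxy-3-(hydroxymethyl)cyclohexyl benzoate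
Conditions: AcOH/H2O (4:1), 40 °C
Reagents that add atoms: none
Why: Acid-catalysed ketal hydrolysis opens ring B and frees the C7 and C2 hydroxyls without touching any stereocentre, and benzoyl migration is slow in weakly acidic medium.

Step 10
Reactants: 19 tetraol monobenzoate; 15 benzoyl chloride
Product: 20 [(1S,2R,5R,6S)-5-(benzoyloxy)-1,2,6-trihydroxycyclohexyl]methyl benzoate (target)
Conditions: 15 (1.05 equiv), pyridine, CH2Cl2, −40 to −20 °C
Reagents that add atoms: none
Why: Kinetically selective acylation with one equivalent of acid chloride at low temperature takes the only primary hydroxyl (C7) ahead of the two flanked secondary hydroxyls and the tertiary one, and the cold conditions suppress benzoyl migration from C5 to C6.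

## Compound list

1 | 2,2-dimethyl-1,3-dioxan-5-one | CC1(C)OCC(=O)CO1 | starting material
2 | (R)-1-amino-2-(methoxymethyl)pyrrolidine (RAMP) | COC[C@H]1CCCN1N | starting material
3 | RAMP hydrazone of 1 | COC[C@H]1CCCN1N=C1COC(C)(C)OC1 | intermediate
4 | 5-bromopent-1-ene | C=CCCCBr | starting material
5 | lithium azaenolate of 3 | COC[C@H]1CCCN1N([Li])C1=COC(C)(C)OC1 | intermediate
6 | (4R)-pent-4-enyl RAMP hydrazone (C=N geometry of no consequence, left open) | COC[C@H]1CCCN1N=C1COC(C)(C)O[C@@H]1CCCC=C | intermediate
7 | (4R)-2,2-dimethyl-4-[3-(1,2,4-trioxolan-3-yl)propyl]-1,3-dioxan-5-one (both epimers at the ozonide carbon) | O=C1COC(C)(C)O[C@@H]1CCCC1OCOO1 | intermediate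
8 | (4R)-2,2-dimethyl-4-(4-oxobutyl)-1,3-dioxan-5-one | O=CCCC[C@H]1OC(C)(C)OCC1=O | intermediate
9 | Breslow hydroxy-enamine from 8 and the carbene (C6 bound to the triazolylidene carbon, enol geometry left open; configuration of the catalyst not encoded in this SMILES or in that of the triazolium salt) | O=C1COC(C)(C)O[C@@H]1CCCC(O)=C1N(c2c(F)c(F)c(F)c(F)c2F)N=C2COC3Cc4ccccc4C3N12 | intermediate
10 | (4aS,8aR)-4a-hydroxy-2,2-dimethylhexahydro-4H-1,3-benzodioxin-5-one | O=C1CCC[C@H]2OC(C)(C)OC[C@@]12O | intermediate
11 | C5=C6 triisopropylsilyl enol ether of 10, C1 hydroxyl free | CC(C)[Si](C(C)C)(C(C)C)OC1=CCC[C@H]2OC(C)(C)OC[C@@]12O | intermediate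
12 | 5,6-epoxide of 11 on the face of the C1 hydroxyl | CC(C)[Si](C(C)C)(C(C)C)O[C@@]12O[C@@H]1CC[C@H]1OC(C)(C)OC[C@@]21O | intermediate
13 | (4aS,6R,8aR)-4a-hydroxy-2,2-dimethyl-6-[(triisopropylsilyl)oxy]hexahydro-4H-1,3-benzodioxin-5-one | O=C1[C@H](O[Si](C(C)C)(C(C)C)C(C)C)CC[C@H]2OC(C)(C)OC[C@@]12O | intermediate
14 | (4aS,6R,8aR)-4a,6-dihydroxy-2,2-dimethylhexahydro-4H-1,3-benzodioxin-5-one | O=C1[C@H](O)CC[C@H]2OC(C)(C)OC[C@@]12O | intermediate
15 | benzoyl chloride | O=C(Cl)c1ccccc1 | starting material
16 | (4aS,6R,8aR)-4a-hydroxy-2,2-dimethyl-5-oxohexahydro-4H-1,3-benzodioxin-6-yl benzoate | O=C1[C@H](OC(=O)c3ccccc3)CC[C@H]2OC(C)(C)OC[C@@]12O | intermediate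
17 | tetramethylammonium diacetoxy(alkoxy)hydroborate of 16 (boron on the C1 oxygen) | C[N+](C)(C)C.O=C1[C@H](OC(=O)c3ccccc3)CC[C@H]2OC(C)(C)OC[C@@]12O[BH-](OC(C)=O)OC(C)=O | intermediate
18 | (4aR,5S,6R,8aR)-4a,5-dihydroxy-2,2-dimethylhexahydro-4H-1,3-benzodioxin-6-yl benzoate | O[C@H]1[C@H](OC(=O)c3ccccc3)CC[C@H]2OC(C)(C)OC[C@@]12O | intermediate
19 | (1R,2S,3S,4R)-2,3,4-trihydroxy-3-(hydroxymethyl)cyclohexyl benzoate | OC[C@]1(O)[C@H](O)CC[C@@H](OC(=O)c2ccccc2)[C@@H]1O | intermediate
20 | [(1S,2R,5R,6S)-5-(benzoyloxy)-1,2,6-trihydroxycyclohexyl]methyl benzoate | O=C(OC[C@]1(O)[C@H](O)CC[C@@H](OC(=O)c2ccccc2)[C@@H]1O)c1ccccc1 | target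

Total step count: 10. Longest linear sequence: 10 steps (1 to 20).

## Steps most likely to fail

**Step 4.** Three processes threaten this step:
- erosion of facial selectivity at C1, through reversible benzoin addition;
- competing aldol closure through the C5 enol;
- amine-induced loss of configuration at C2 before cyclisation.

The fallback sets out from 8 and forms the same C1–C6 bond reductively under non-basic conditions. SmI2 (2.2 equiv) with t-BuOH in THF at −78 °C turns the aldehyde into a ketyl, which adds to the samarium-bound ketone along the same axial path (intramolecular pinacol coupling). This should give the chelation-derived cis-diol (4aR,5R,8aR)-2,2-dimethylhexahydro-4H-1,3-benzodioxine-4a,5-diol F1. Parikh–Doering oxidation (SO3·pyridine, DMSO, Et3N) of its secondary C6 carbinol, which does not cleave the diol, rejoins the route at 10.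

**Step 6.** The risk is poor facial selectivity in oxygen delivery to the enol ether, if the bulk of the silyl group outweighs hydroxyl direction.

The fallback makes the oxidation stereoconvergent. It sets out from 11 under the same oxidation and desilylation. Attack on the lower face leads through the bottom-face silyloxy epoxide F2 and the C5-epimeric silyl ether F3 to the C5-epimeric hydroxy ketol (4aS,6S,8aR)-4a,6-dihydroxy-2,2-dimethylhexahydro-4H-1,3-benzodioxin-5-one F4, which is separated from 14. While 14 goes on through step 7, F4 undergoes a Mitsunobu reaction (PPh3, DIAD, benzoic acid, toluene, 0 °C to rt). Benzoate displaces the activated equatorial α-keto hydroxyl with inversion, the tertiary C1 hydroxyl being inert, so both epimers meet at 16.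

**Step 8.** The risk is sluggish exchange of the hindered tertiary C1 hydroxyl onto boron, which would lead to no reduction or to undirected hydride attack on the lower face.

The fallback changes the order of events so that a secondary hydroxyl carries the boron. It sets out from 14, whose C5 and C1 hydroxyls both lie on the top face. Me4NBH(OAc)3 in MeCN/AcOH should then deliver hydride from that face and give the triol (4aR,5S,6R,8aR)-2,2-dimethylhexahydro-4H-1,3-benzodioxine-4a,5,6-triol F5. One equivalent of 15 in pyridine/CH2Cl2 at −20 °C then acylates the C5 hydroxyl. This is the less hindered secondary carbinol, since the C6 hydroxyl sits on the concave face next to quaternary C1. The route is rejoined at 18.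

## Further compounds

F1 | step 4 | (4aR,5R,8aR)-2,2-dimethylhexahydro-4H-1,3-benzodioxine-4a,5-diol | O[C@@H]1CCC[C@H]2OC(C)(C)OC[C@@]12O
F2 | step 6 | 5,6-epoxide of 11 on the face opposite the C1 hydroxyl | CC(C)[Si](C(C)C)(C(C)C)O[C@]12O[C@H]1CC[C@H]1OC(C)(C)OC[C@@]21O
F3 | step 6 | (4aS,6S,8aR)-4a-hydroxy-2,2-dimethyl-6-[(triisopropylsilyl)oxy]hexahydro-4H-1,3-benzodioxin-5-one | O=C1[C@@H](O[Si](C(C)C)(C(C)C)C(C)C)CC[C@H]2OC(C)(C)OC[C@@]12O
F4 | step 6 | (4aS,6S,8aR)-4a,6-dihydroxy-2,2-dimethylhexahydro-4H-1,3-benzodioxin-5-one | O=C1[C@@H](O)CC[C@H]2OC(C)(C)OC[C@@]12O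
F5 | step 8 | (4aR,5S,6R,8aR)-2,2-dimethylhexahydro-4H-1,3-benzodioxine-4a,5,6-triol | O[C@H]1[C@H](O)CC[C@H]2OC(C)(C)OC[C@@]12O
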